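**Retrosynthetic overview**

1. The strategy rests on ring A, a pentasubstituted benzene with meta oxygens: C1–OMe, C2–H, C3–OH, 4-hydroxybenzyl groups at C4 and C6, and C5 carrying the CH2CH2 link to ring B. C1–C4 map onto a 1,1-dimethoxy-3-silyloxy-diene and C5–C6 onto a polarised alkyne.
2. Ring A is the only ring built. It is closed by a [4+2] benzannulation of diene 15 with aryl ynone 10 (bonds C4–C5 and C1–C6), and it aromatises by loss of methanol. The four other benzene rings are bought.
3. After the key step, the C6 aroyl group is reduced to the benzyl CH2 (hydride, then silane/acid) and the four benzyl ethers are removed by hydrogenolysis.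
4. Ynone 10 comes from acyl Sonogashira coupling of butynyl arene 8 with 4-(benzyloxy)benzoyl chloride. Alkyne 8 comes from ring-B bromide 5 by Heck reaction with allyl alcohol and Ohira–Bestmann homologation. Bromide 5 comes from 2-bromo-4-hydroxybenzaldehyde by benzylation, aryl Grignard addition and ionic reduction.
5. Diene 15 comes from C-acylation of 1,1-dimethoxyethene with O-benzylphloretic acid chloride, then (Z)-selective silyl enol ether formation.

Key step: step 10

Remark: the target has no stereocentre and no stereogenic double bond, so it is achiral and needs no enantiocontrol; the only geometric element in the route is the (Z)-enol ether of diene 15.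

**Route**

Step 1
Reactants: 1 2-bromo-4-hydroxybenzaldehyde
Product: 2 4-(benzyloxy)-2-bromobenzaldehyde
Conditions: BnBr, K2CO3, DMF, rt
Reagents that add atoms: benzyl bromide, BrCc1ccccc1
Why: Williamson ether synthesis on an acidic para-formyl phenol should proceed cleanly, and the aldehyde and aryl bromide are inert to carbonate.

Step 2
Reactants: 2 4-(benzyloxy)-2-bromobenzaldehyde; 3 4-(benzyloxy)phenylmagnesium bromide (commercial THF solution)
Product: 4 (±)-[4-(benzyloxy)-2-bromophenyl][4-(benzyloxy)phenyl]methanol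
Conditions: THF, −10 °C → rt; aq NH4Cl
Reagents that add atoms: none
Why: Grignard addition to the aldehyde is much faster than Mg/Br exchange at the aryl bromide at this temperature; the new carbinol centre is racemic and is removed in step 3.

Step 3
Reactants: 4 (±)-[4-(benzyloxy)-2-bromophenyl][4-(benzyloxy)phenyl]methanol
Product: 5 4-(benzyloxy)-1-[4-(benzyloxy)benzyl]-2-bromobenzene
Conditions: Et3SiH, TFA, CH2Cl2, 0 °C
Reagents that add atoms: none
Why: Ionic hydrogenation (Kursanov–Parnes): the carbinol ionises to a cation stabilised by two para-alkoxyaryl rings and is trapped by the silane, while aryl benzyl ethers and the aryl bromide survive cold dilute TFA.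

Step 4
Reactants: 5 4-(benzyloxy)-1-[4-(benzyloxy)benzyl]-2-bromobenzene; 6 allyl alcohol (prop-2-en-1-ol)
Product: 7 3-{5-(benzyloxy)-2-[4-(benzyloxy)benzyl]phenyl}propanal
Conditions: Pd(OAc)2 (5 mol%), Bu4NCl, NaHCO3, DMF, 80 °C
Reagents that add atoms: none
Why: Heck reaction under Jeffery conditions: terminal arylation of allyl alcohol, β-hydride elimination toward the carbinol carbon and enol tautomerisation should give the saturated 3-arylpropanal directly.

Step 5
Reactants: 7 3-{5-(benzyloxy)-2-[4-(benzyloxy)benzyl]phenyl}propanal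
Product: 8 4-(benzyloxy)-1-[4-(benzyloxy)benzyl]-2-(but-3-yn-1-yl)benzene
Conditions: dimethyl (1-diazo-2-oxopropyl)phosphonate, K2CO3, MeOH/THF, 0 °C → rt
Reagents that add atoms: dimethyl (1-diazo-2-oxopropyl)phosphonate, COP(=O)(OC)C(=[N+]=[N-])C(C)=O
Why: Ohira–Bestmann modification of the Seyferth–Gilbert homologation converts an enolisable aldehyde into the terminal alkyne under mild carbonate conditions that the benzyl ethers tolerate.

Step 6
Reactants: 8 4-(benzyloxy)-1-[4-(benzyloxy)benzyl]-2-(but-3-yn-1-yl)benzene; 9 4-(benzyloxy)benzoyl chloride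
Product: 10 1-[4-(benzyloxy)phenyl]-5-{5-(benzyloxy)-2-[4-(benzyloxy)benzyl]phenyl}pent-2-yn-1-one
Conditions: PdCl2(PPh3)2 (2 mol%), CuI (4 mol%), Et3N, THF, rt
Reagents that add atoms: none
Why: Acyl Sonogashira coupling of a terminal alkyne with an aroyl chloride should give the ynone in one step at room temperature, without strong base that could isomerise the propargylic CH2.

Step 7
Reactants: 11 3-[4-(benzyloxy)phenyl]propanoic acid (O-benzylphloretic acid)
Product: 12 3-[4-(benzyloxy)phenyl]propanoyl chloride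
Conditions: (COCl)2, cat. DMF, CH2Cl2, 0 °C → rt; evaporation
Reagents that add atoms: oxalyl chloride, ClC(=O)C(=O)Cl
Why: Vilsmeier-catalysed acid chloride formation is neutral enough to leave the aryl benzyl ether intact and gives only gaseous by-products.

Step 8
Reactants: 12 3-[4-(benzyloxy)phenyl]propanoyl chloride; 13 1,1-dimethoxyethene (3 equiv)
Product: 14 5-[4-(benzyloxy)phenyl]-1,1-dimethoxypent-1-en-3-one
Conditions: Et2O, 0 °C → rt; volatiles removed in vacuo, no aqueous work-up
Reagents that add atoms: none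
Why: C-acylation of a ketene acetal by an acid chloride: the nucleophilic CH2 attacks the acyl chloride, the dimethoxycarbenium ion loses a proton, and a second equivalent of ketene acetal consumes the HCl as methyl acetate and chloromethane, so all by-products are volatile.

Step 9
Reactants: 14 5-[4-(benzyloxy)phenyl]-1,1-dimethoxypent-1-en-3-one
Product: 15 (3Z)-5-[4-(benzyloxy)phenyl]-1,1-dimethoxy-3-(trimethylsilyloxy)penta-1,3-diene
Conditions: TMSOTf, Et3N, Et2O, 0 °C → rt; pentane, decanted from the ammonium salt under Ar, concentrated, used crude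
Reagents that add atoms: trimethylsilyl trifluoromethanesulfonate, C[Si](C)(C)OS(=O)(=O)C(F)(F)F
Why: Soft enolisation: O-silylation of the vinylogous-ester carbonyl followed by amine deprotonation at the only enolisable CH2 should give, under these equilibrating conditions, the (Z)-silyl enol ether with OSiMe3 cis to the CH2Ar group, so the benzyl arm points away from the ketene-acetal arm.

Step 10
Reactants: 10 1-[4-(benzyloxy)phenyl]-5-{5-(benzyloxy)-2-[4-(benzyloxy)benzyl]phenyl}pent-2-yn-1-one; 15 (3Z)-5-[4-(benzyloxy)phenyl]-1,1-dimethoxy-3-(trimethylsilyloxy)penta-1,3-diene (2.5 equiv)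
Product: 18 {3-[4-(benzyloxy)benzyl]-2-(2-{5-(benzyloxy)-2-[4-(benzyloxy)benzyl]phenyl}ethyl)-4-hydroxy-6-methoxyphenyl}[4-(benzyloxy)phenyl]methanone, via cyclohexadiene cycloadduct 16 (not isolated), via aryl trimethylsilyl ether 17 (not isolated)
Conditions: toluene (ca. 1 M), 120 °C, sealed tube; then 1 M HCl, THF, rt
Reagents that add atoms: none
Why: In a thermal, strongly polarised [4+2] cycloaddition the nucleophilic diene terminus C4 (the enol-ether carbon bearing the benzyl group) bonds to the electrophilic β-carbon of the ynone and the ketene-acetal carbon C1 bonds to the α-carbon, either concertedly and asynchronously or by a Mukaiyama–Michael addition followed by ring closure. The closest known reaction type is the Diels–Alder/aromatisation of 1,1-dialkoxy-3-silyloxybutadienes with acetylenic ketones and esters, which gives resorcinol monoethers with the carbonyl flanked by OMe and the alkyne substituent. Ring A closes as a six-membered carbocycle by cycloaddition (bonds C4–C5 and C1–C6) to give 1,4-cyclohexadiene 16, which loses methanol across C1/C4 and aromatises to silyl ether 17; the acid work-up then frees the C3 phenol while C1 keeps its methyl ether. The only new stereocentre (C4 of 16) is transient and is destroyed on aromatisation, so no stereocontrol is needed. The step needs regioselectivity, secured by the matched push–pull polarisation of diene and ynone, and a diene that can reach the s-cis form, secured by the (Z)-enol ether geometry (benzyl group outward, 1,5-hydrogen shift geometrically impossible); the aroyl group activates the alkyne and is the latent C6 benzylic carbon.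

Step 11
Reactants: 18 {3-[4-(benzyloxy)benzyl]-2-(2-{5-(benzyloxy)-2-[4-(benzyloxy)benzyl]phenyl}ethyl)-4-hydroxy-6-methoxyphenyl}[4-(benzyloxy)phenyl]methanone
Product: 19 (±)-{3-[4-(benzyloxy)benzyl]-2-(2-{5-(benzyloxy)-2-[4-(benzyloxy)benzyl]phenyl}ethyl)-4-hydroxy-6-methoxyphenyl}[4-(benzyloxy)phenyl]methanol
Conditions: LiAlH4 (excess), THF, 0 °C → rt; aq Rochelle salt; used crude
Reagents that add atoms: none
Why: Hydride reduction with the small, strong donor LiAlH4 is chosen because the ketone is flanked by two ortho substituents and carries a para-phenoxide, which would make borohydride sluggish; the racemic carbinol centre is removed in step 12, and any over-reduction through the p-quinone methide would only give 20 early.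

Step 12
Reactants: 19 (±)-{3-[4-(benzyloxy)benzyl]-2-(2-{5-(benzyloxy)-2-[4-(benzyloxy)benzyl]phenyl}ethyl)-4-hydroxy-6-methoxyphenyl}[4-(benzyloxy)phenyl]methanol
Product: 20 2,4-bis[4-(benzyloxy)benzyl]-3-(2-{5-(benzyloxy)-2-[4-(benzyloxy)benzyl]phenyl}ethyl)-5-methoxyphenol
Conditions: Et3SiH, TFA, CH2Cl2, −20 → 0 °C
Reagents that add atoms: none
Why: Ionic hydrogenation (Kursanov–Parnes): the doubly benzylic carbinol ionises readily to a cation stabilised by the para-benzyloxy ring and by the ortho-methoxy/para-hydroxy ring A (a protonated p-quinone methide), which excess silane reduces before it can alkylate another arene.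

Step 13
Reactants: 20 2,4-bis[4-(benzyloxy)benzyl]-3-(2-{5-(benzyloxy)-2-[4-(benzyloxy)benzyl]phenyl}ethyl)-5-methoxyphenol
Product: 21 2,4-bis(4-hydroxybenzyl)-3-{2-[5-hydroxy-2-(4-hydroxybenzyl)phenyl]ethyl}-5-methoxyphenol (target, CNP0147493.0)
Conditions: H2 (1 atm), 10% Pd/C, EtOAc/MeOH, rt
Reagents that add atoms: none
Why: Catalytic hydrogenolysis cleaves the four aryl benzyl ethers, whereas the diarylmethane C–C bonds, the ethylene bridge and the aryl methyl ether are inert under these conditions.

**Compound list**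

1 | 2-bromo-4-hydroxybenzaldehyde | O=Cc1ccc(O)cc1Br | starting material
2 | 4-(benzyloxy)-2-bromobenzaldehyde | O=Cc1ccc(OCc2ccccc2)cc1Br | intermediate
3 | 4-(benzyloxy)phenylmagnesium bromide | Br[Mg]c1ccc(OCc2ccccc2)cc1 | starting material
4 | (±)-[4-(benzyloxy)-2-bromophenyl][4-(benzyloxy)phenyl]methanol | OC(c1ccc(OCc2ccccc2)cc1)c1ccc(OCc2ccccc2)cc1Br | intermediate
5 | 4-(benzyloxy)-1-[4-(benzyloxy)benzyl]-2-bromobenzene | Brc1cc(OCc2ccccc2)ccc1Cc1ccc(OCc2ccccc2)cc1 | intermediate
6 | allyl alcohol | C=CCO | starting material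
7 | 3-{5-(benzyloxy)-2-[4-(benzyloxy)benzyl]phenyl}propanal | O=CCCc1cc(OCc2ccccc2)ccc1Cc1ccc(OCc2ccccc2)cc1 | intermediate
8 | 4-(benzyloxy)-1-[4-(benzyloxy)benzyl]-2-(but-3-yn-1-yl)benzene | C#CCCc1cc(OCc2ccccc2)ccc1Cc1ccc(OCc2ccccc2)cc1 | intermediate
9 | 4-(benzyloxy)benzoyl chloride | ClC(=O)c1ccc(OCc2ccccc2)cc1 | starting material
10 | 1-[4-(benzyloxy)phenyl]-5-{5-(benzyloxy)-2-[4-(benzyloxy)benzyl]phenyl}pent-2-yn-1-one | O=C(C#CCCc1cc(OCc2ccccc2)ccc1Cc1ccc(OCc2ccccc2)cc1)c1ccc(OCc2ccccc2)cc1 | intermediate
11 | 3-[4-(benzyloxy)phenyl]propanoic acid | OC(=O)CCc1ccc(OCc2ccccc2)cc1 | starting material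
12 | 3-[4-(benzyloxy)phenyl]propanoyl chloride | ClC(=O)CCc1ccc(OCc2ccccc2)cc1 | intermediate
13 | 1,1-dimethoxyethene | COC(=C)OC | starting material
14 | 5-[4-(benzyloxy)phenyl]-1,1-dimethoxypent-1-en-3-one | COC(OC)=CC(=O)CCc1ccc(OCc2ccccc2)cc1 | intermediate
15 | (3Z)-5-[4-(benzyloxy)phenyl]-1,1-dimethoxy-3-(trimethylsilyloxy)penta-1,3-diene | COC(OC)=C/C(O[Si](C)(C)C)=C/Cc1ccc(OCc2ccccc2)cc1 | intermediate
16 | (±)-cyclohexa-1,4-diene cycloadduct: 6,6-dimethoxy-4-(trimethylsilyloxy) ring with 3-[4-(benzyloxy)benzyl], 2-(arylethyl) and 1-[4-(benzyloxy)benzoyl] groups | COC1(OC)C=C(O[Si](C)(C)C)C(Cc2ccc(OCc3ccccc3)cc2)C(CCc2cc(OCc3ccccc3)ccc2Cc2ccc(OCc3ccccc3)cc2)=C1C(=O)c1ccc(OCc2ccccc2)cc1 | intermediate (not isolated)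
17 | O-trimethylsilyl ether of 18 | COc1cc(O[Si](C)(C)C)c(Cc2ccc(OCc3ccccc3)cc2)c(CCc2cc(OCc3ccccc3)ccc2Cc2ccc(OCc3ccccc3)cc2)c1C(=O)c1ccc(OCc2ccccc2)cc1 | intermediate (not isolated)
18 | {3-[4-(benzyloxy)benzyl]-2-(2-{5-(benzyloxy)-2-[4-(benzyloxy)benzyl]phenyl}ethyl)-4-hydroxy-6-methoxyphenyl}[4-(benzyloxy)phenyl]methanone | COc1cc(O)c(Cc2ccc(OCc3ccccc3)cc2)c(CCc2cc(OCc3ccccc3)ccc2Cc2ccc(OCc3ccccc3)cc2)c1C(=O)c1ccc(OCc2ccccc2)cc1 | intermediate
19 | (±)-{3-[4-(benzyloxy)benzyl]-2-(2-{5-(benzyloxy)-2-[4-(benzyloxy)benzyl]phenyl}ethyl)-4-hydroxy-6-methoxyphenyl}[4-(benzyloxy)phenyl]methanol | COc1cc(O)c(Cc2ccc(OCc3ccccc3)cc2)c(CCc2cc(OCc3ccccc3)ccc2Cc2ccc(OCc3ccccc3)cc2)c1C(O)c1ccc(OCc2ccccc2)cc1 | intermediate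
20 | 2,4-bis[4-(benzyloxy)benzyl]-3-(2-{5-(benzyloxy)-2-[4-(benzyloxy)benzyl]phenyl}ethyl)-5-methoxyphenol | COc1cc(O)c(Cc2ccc(OCc3ccccc3)cc2)c(CCc2cc(OCc3ccccc3)ccc2Cc2ccc(OCc3ccccc3)cc2)c1Cc1ccc(OCc2ccccc2)cc1 | intermediate
21 | 2,4-bis(4-hydroxybenzyl)-3-{2-[5-hydroxy-2-(4-hydroxybenzyl)phenyl]ethyl}-5-methoxyphenol | COc1cc(O)c(Cc2ccc(O)cc2)c(CCc2cc(O)ccc2Cc2ccc(O)cc2)c1Cc1ccc(O)cc1 | target

**Step count and risks**

Total step count: 13. Longest linear sequence: 10 steps (steps 1–6, then 10–13); the diene branch (steps 7–9) is three steps.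

Steps most likely to fail:

1. Step 10. The cycloaddition may be slower than thermal desilylation or decomposition of the diene, because both bonding termini are substituted and the 4-alkoxyaroyl group is only a moderate activator; any (E)-enol ether present would not react at all. The fallback changes the dienophile class and moves the aryl–carbon bond to after the benzannulation. It sets out from alkyne 8: deprotonation with n-BuLi and formylation with DMF (THF, −78 °C, inverse quench into aqueous KH2PO4) should give 5-{5-(benzyloxy)-2-[4-(benzyloxy)benzyl]phenyl}pent-2-ynal F1, a smaller and more electrophilic dienophile. Heating F1 with diene 15 in toluene should give, through the cyclohexadiene cycloadduct F2 and the aryl trimethylsilyl ether F3 (neither isolated), after the same acid work-up 3-[4-(benzyloxy)benzyl]-2-(2-{5-(benzyloxy)-2-[4-(benzyloxy)benzyl]phenyl}ethyl)-4-hydroxy-6-methoxybenzaldehyde F4. Addition of Grignard reagent 3 (3 equiv, THF, 0 °C → rt; the first equivalent is consumed by the phenol) should then give carbinol 19, where the route is rejoined.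

2. Step 4. Oxidative addition to the ortho-substituted aryl bromide may be slow, and at the temperature then needed the insertion can give branched product, β-hydride elimination can go the wrong way (cinnamyl alcohol), and the product aldehyde can undergo aldol condensation. The fallback replaces the Heck reaction by a B-alkyl Suzuki–Miyaura coupling and sets out from bromide 5. Acrolein diethyl acetal is hydroborated with 9-BBN (THF, rt) to give 9-(3,3-diethoxypropyl)-9-borabicyclo[3.3.1]nonane F5. This is coupled in the same flask with 5 (PdCl2(dppf), aq K3PO4, THF/DMF, 60 °C) to give 4-(benzyloxy)-1-[4-(benzyloxy)benzyl]-2-(3,3-diethoxypropyl)benzene F6. Mild hydrolysis (1 M HCl, THF, rt) returns aldehyde 7.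

3. Step 8. With this enolisable acid chloride the intermediate dimethoxycarbenium ion may be demethylated by chloride (giving the β-keto ester) or the acid chloride may be dehydrochlorinated, instead of clean C-acylation; the product is also sensitive to hydrolysis on isolation. The fallback makes the C4–C5 bond of the diene skeleton by enolate alkylation and sets out from ketene acetal 13. Acylation of 13 with acetyl chloride, the parent case of this reaction with a distillable product, gives 4,4-dimethoxybut-3-en-2-one F7. Its kinetic lithium enolate (LDA, THF, −78 °C) is alkylated at the methyl carbon with commercial 4-(benzyloxy)benzyl bromide to give enone 14.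

**Further compounds**

F1 | step 10 | 5-{5-(benzyloxy)-2-[4-(benzyloxy)benzyl]phenyl}pent-2-ynal | O=CC#CCCc1cc(OCc2ccccc2)ccc1Cc1ccc(OCc2ccccc2)cc1
F2 | step 10 | (±)-cyclohexa-1,4-diene cycloadduct of F1 and 15 (6,6-dimethoxy-4-trimethylsilyloxy-1-carbaldehyde) | COC1(OC)C=C(O[Si](C)(C)C)C(Cc2ccc(OCc3ccccc3)cc2)C(CCc2cc(OCc3ccccc3)ccc2Cc2ccc(OCc3ccccc3)cc2)=C1C=O
F3 | step 10 | O-trimethylsilyl ether of F4 | COc1cc(O[Si](C)(C)C)c(Cc2ccc(OCc3ccccc3)cc2)c(CCc2cc(OCc3ccccc3)ccc2Cc2ccc(OCc3ccccc3)cc2)c1C=O
F4 | step 10 | 3-[4-(benzyloxy)benzyl]-2-(2-{5-(benzyloxy)-2-[4-(benzyloxy)benzyl]phenyl}ethyl)-4-hydroxy-6-methoxybenzaldehyde | COc1cc(O)c(Cc2ccc(OCc3ccccc3)cc2)c(CCc2cc(OCc3ccccc3)ccc2Cc2ccc(OCc3ccccc3)cc2)c1C=O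
F5 | step 4 | 9-(3,3-diethoxypropyl)-9-borabicyclo[3.3.1]nonane | CCOC(CCB1C2CCCC1CCC2)OCC
F6 | step 4 | 4-(benzyloxy)-1-[4-(benzyloxy)benzyl]-2-(3,3-diethoxypropyl)benzene | CCOC(CCc1cc(OCc2ccccc2)ccc1Cc1ccc(OCc2ccccc2)cc1)OCC
F7 | step 8 | 4,4-dimethoxybut-3-en-2-one | COC(OC)=CC(C)=O
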